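Rings are lettered A–E from the 2,4,6-trihydroxyphenoxy end; in ring C, C1 carries the oxygen to ring B and C4 the oxygen to ring D. Ring C is built last from two fragments that already hold all four ether oxygens, so no C–O coupling is attempted at C4, crowded between C3–OH and C5–OH. C1 and C2 come from the A–B aryl ethynyl ether 22, C3–C6 from the D–E 4-aryloxy-3-ethoxycyclobutenone 10. One thermal benzannulation forms C1–C6 and C2–C3, re-forms C3–C4 and gives C3–OH, exploiting the meta relationship of the C1 and C3 oxygens. BBr3 then frees all fourteen hydroxyls.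

Key step: step 10

Remark: 28 has no stereocentre and is achiral, so there is no enantiomer to select; the stereocentres of 10, 24 and 26 are racemic and vanish on aromatisation.

Abbreviations in names: ArDE = 3,4,5-trimethoxy-2-(3,4,5-trimethoxyphenoxy)phenyl; ArAB = 2,3,4-trimethoxy-6-(2,4,6-trimethoxyphenoxy)phenyl.

Step 1
Reactants: 1 2-bromo-3,4,5-trimethoxybenzaldehyde; 2 3,4,5-trimethoxyphenol
Product: 3 3,4,5-trimethoxy-2-(3,4,5-trimethoxyphenoxy)benzaldehyde
Conditions: CuI (10 mol%), picolinic acid (20 mol%), K3PO4, DMSO, 90 °C, Ar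
Reagents that add atoms: none
Why: Ullmann diaryl ether coupling in which the ortho-formyl group activates the C–Br bond, the phenol is unhindered, and the ligand system tolerates the flanking methoxy group.

Step 2
Reactants: 3 3,4,5-trimethoxy-2-(3,4,5-trimethoxyphenoxy)benzaldehyde
Product: 5 3,4,5-trimethoxy-2-(3,4,5-trimethoxyphenoxy)phenol (D–E phenol), via aryl formate 4 (not isolated)
Conditions: mCPBA, CH2Cl2, 0 °C → rt; then K2CO3 (cat.), MeOH, rt
Reagents that add atoms: mCPBA, OOC(=O)c1cccc(Cl)c1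
Why: Baeyer–Villiger (Dakin-type) oxidation in which the electron-rich aryl group, carrying ortho and para oxygen donors, migrates in preference to hydrogen, and the formate is removed by methanolysis.

Step 3
Reactants: 5 D–E phenol
Product: 6 2-[3,4,5-trimethoxy-2-(3,4,5-trimethoxyphenoxy)phenoxy]acetic acid
Conditions: BrCH2CO2H, NaH (2.5 equiv), THF, 0 °C → reflux; then 1 M HCl
Reagents that add atoms: bromoacetic acid, OC(=O)CBr
Why: Williamson ether synthesis of an aryloxyacetic acid from the sodium phenoxide and sodium bromoacetate at a primary, carboxylate-activated carbon.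

Step 4
Reactants: 6 ArDE-oxyacetic acid; 7 ethoxyacetylene
Product: 10 racemic 3-ethoxy-4-[3,4,5-trimethoxy-2-(3,4,5-trimethoxyphenoxy)phenoxy]cyclobut-2-en-1-one, via acid chloride 8 (not isolated), via aryloxyketene 9 (not isolated)
Conditions: (COCl)2, DMF (cat.), CH2Cl2, 0 °C → rt, evaporate; then 7 (3 equiv), Et3N (slow addition), CH2Cl2, 0 °C → rt
Reagents that add atoms: none
Why: Dehydrochlorination of 8 gives aryloxyketene 9, and the ketene–ynol ether [2+2] cycloaddition joins the nucleophilic CH terminus of 7 to the ketene carbonyl carbon, which gives the 3-ethoxy-4-aryloxy regioisomer; the C4 stereocentre forms racemic and needs no control because step 10 destroys it.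

Step 5
Reactants: 11 5-bromo-1,2,3-trimethoxybenzene
Product: 12 6-bromo-2,3,4-trimethoxybenzaldehyde
Conditions: Cl2CHOMe, TiCl4, CH2Cl2, 0 °C; then H2O
Reagents that add atoms: dichloromethyl methyl ether, COC(Cl)Cl; water, O
Why: Rieche formylation, for which the only two free positions are equivalent, each ortho to one methoxy group and para to another, so a single aldehyde is expected.

Step 6
Reactants: 12 6-bromo-2,3,4-trimethoxybenzaldehyde; 13 2,4,6-trimethoxyphenol
Product: 14 2,3,4-trimethoxy-6-(2,4,6-trimethoxyphenoxy)benzaldehyde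
Conditions: CuI (10 mol%), picolinic acid (20 mol%), K3PO4, degassed DMSO, 90 °C, Ar
Reagents that add atoms: none
Why: Ullmann diaryl ether coupling in which the bromide has the activating formyl group as its only ortho substituent, which offsets the two ortho methoxy groups of the phenol; oxygen is excluded because 13 oxidises easily.

Step 7
Reactants: 14 2,3,4-trimethoxy-6-(2,4,6-trimethoxyphenoxy)benzaldehyde
Product: 16 2,3,4-trimethoxy-6-(2,4,6-trimethoxyphenoxy)phenol (A–B phenol), via aryl formate 15 (not isolated)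
Conditions: mCPBA, CH2Cl2, 0 °C → rt; then K2CO3 (cat.), MeOH, rt
Reagents that add atoms: mCPBA, OOC(=O)c1cccc(Cl)c1
Why: Baeyer–Villiger (Dakin-type) oxidation of a benzaldehyde with two ortho and one para oxygen donors, so aryl migration to the formate should dominate, followed by methanolysis.

Step 8
Reactants: 16 A–B phenol; 17 trichloroethylene
Product: 19 1-{[(E)-1,2-dichloroethenyl]oxy}-2,3,4-trimethoxy-6-(2,4,6-trimethoxyphenoxy)benzene, via dichloroacetylene 18 (not isolated)
Conditions: K2CO3, DMF, 70 °C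
Reagents that add atoms: none
Why: Base-induced elimination from 17 gives dichloroacetylene, to which the phenoxide adds in anti fashion (nucleophilic vinylation), giving the (E)-1,2-dichlorovinyl ether.

Step 9
Reactants: 19 ArAB (E)-1,2-dichlorovinyl ether
Product: 22 1-(ethynyloxy)-2,3,4-trimethoxy-6-(2,4,6-trimethoxyphenoxy)benzene (A–B ynol ether), via chloroethynyl ether 20 (not isolated), via lithium acetylide 21 (not isolated)
Conditions: n-BuLi (2.3 equiv), THF, −78 → −40 °C; then H2O, −78 °C; used at once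
Reagents that add atoms: none
Why: Vinylic deprotonation and β-elimination of LiCl give the chloroalkyne, lithium–chlorine exchange gives the acetylide, and protonation gives the terminal aryl ynol ether, a sequence fast enough at −78 °C to outrun ring lithiation.

Step 10
Reactants: 10 racemic D–E cyclobutenone; 22 A–B ynol ether
Product: 27 3-ethoxy-5-[2,3,4-trimethoxy-6-(2,4,6-trimethoxyphenoxy)phenoxy]-2-[3,4,5-trimethoxy-2-(3,4,5-trimethoxyphenoxy)phenoxy]phenol, via vinylketene 23 (not isolated), via vinylcyclobutenone 24 (not isolated), via dienylketene 25 (not isolated), via cyclohexadienone 26 (not isolated)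
Conditions: 10 (1.3 equiv), toluene (0.5 M), 80 → 110 °C, Ar; then KOH, MeOH, rt
Reagents that add atoms: none
Why: Heating opens 10 by 4π electrocyclic cleavage (aryloxy group turning outward) to vinylketene 23, whose ketene C=C adds 22 in a [2+2] to vinylcyclobutenone 24; a second 4π opening gives dienylketene 25, which closes ring C by thermal 6π disrotatory electrocyclisation, and dienone 26 tautomerises to the phenol. This is the Danheiser benzannulation as practised with alkoxyacetylenes, which gives resorcinol monoethers. Ring C therefore closes in an electrocyclic mode, with C1–C6 and C2–C3 made in the [2+2] and C3–C4 in the 6π step; no stereocentre remains in 27. The one selectivity needed is regiochemical: oxygen donation makes the CH terminus of 22 nucleophilic, so it bonds to the ketene carbonyl carbon and the aryloxy-bearing carbon ends up meta to the new hydroxyl and para to the O–D carbon. An aryl ynol ether has no β-hydrogen for retro-ene loss of ketene at these temperatures, and the methanolic KOH finish returns any product that was O-acylated by 23.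

Step 11
Reactants: 27 protected pentamer
Product: 28 5-[2,3,4-trihydroxy-6-(2,4,6-trihydroxyphenoxy)phenoxy]-2-[3,4,5-trihydroxy-2-(3,4,5-trihydroxyphenoxy)phenoxy]benzene-1,3-diol
Conditions: BBr3 (about 3 equiv per ether), CH2Cl2, −78 °C → rt; then degassed H2O, 0 °C; C18 chromatography under Ar
Reagents that add atoms: none
Why: Lewis acid dealkylation of aryl alkyl ethers with boron tribromide cleaves the twelve methyl ethers and the ethyl ether at the alkyl–oxygen bond, and diaryl ethers are inert to it.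

Compound list
1 | 2-bromo-3,4,5-trimethoxybenzaldehyde | O=Cc1cc(OC)c(OC)c(OC)c1Br | starting material
2 | 3,4,5-trimethoxyphenol | COc1cc(O)cc(OC)c1OC | starting material
3 | 3,4,5-trimethoxy-2-(3,4,5-trimethoxyphenoxy)benzaldehyde | O=Cc1cc(OC)c(OC)c(OC)c1Oc1cc(OC)c(OC)c(OC)c1 | intermediate
4 | 3,4,5-trimethoxy-2-(3,4,5-trimethoxyphenoxy)phenyl formate | O=COc1cc(OC)c(OC)c(OC)c1Oc1cc(OC)c(OC)c(OC)c1 | intermediate (not isolated)
5 | 3,4,5-trimethoxy-2-(3,4,5-trimethoxyphenoxy)phenol | Oc1cc(OC)c(OC)c(OC)c1Oc1cc(OC)c(OC)c(OC)c1 | intermediate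
6 | 2-[3,4,5-trimethoxy-2-(3,4,5-trimethoxyphenoxy)phenoxy]acetic acid | OC(=O)COc1cc(OC)c(OC)c(OC)c1Oc1cc(OC)c(OC)c(OC)c1 | intermediate
7 | ethoxyacetylene | CCOC#C | starting material
8 | 2-[3,4,5-trimethoxy-2-(3,4,5-trimethoxyphenoxy)phenoxy]acetyl chloride | ClC(=O)COc1cc(OC)c(OC)c(OC)c1Oc1cc(OC)c(OC)c(OC)c1 | intermediate (not isolated)
9 | 2-[3,4,5-trimethoxy-2-(3,4,5-trimethoxyphenoxy)phenoxy]ethen-1-one (aryloxyketene) | O=C=COc1cc(OC)c(OC)c(OC)c1Oc1cc(OC)c(OC)c(OC)c1 | intermediate (not isolated)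
10 | racemic 3-ethoxy-4-[3,4,5-trimethoxy-2-(3,4,5-trimethoxyphenoxy)phenoxy]cyclobut-2-en-1-one | CCOC1=CC(=O)C1Oc1cc(OC)c(OC)c(OC)c1Oc1cc(OC)c(OC)c(OC)c1 | intermediate
11 | 5-bromo-1,2,3-trimethoxybenzene | COc1cc(Br)cc(OC)c1OC | starting material
12 | 6-bromo-2,3,4-trimethoxybenzaldehyde | O=Cc1c(Br)cc(OC)c(OC)c1OC | intermediate
13 | 2,4,6-trimethoxyphenol | COc1cc(OC)c(O)c(OC)c1 | starting material
14 | 2,3,4-trimethoxy-6-(2,4,6-trimethoxyphenoxy)benzaldehyde | O=Cc1c(OC)c(OC)c(OC)cc1Oc1c(OC)cc(OC)cc1OC | intermediate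
15 | 2,3,4-trimethoxy-6-(2,4,6-trimethoxyphenoxy)phenyl formate | O=COc1c(OC)c(OC)c(OC)cc1Oc1c(OC)cc(OC)cc1OC | intermediate (not isolated)
16 | 2,3,4-trimethoxy-6-(2,4,6-trimethoxyphenoxy)phenol | Oc1c(OC)c(OC)c(OC)cc1Oc1c(OC)cc(OC)cc1OC | intermediate
17 | trichloroethylene | ClC=C(Cl)Cl | starting material
18 | dichloroacetylene | ClC#CCl | intermediate (not isolated)
19 | 1-{[(E)-1,2-dichloroethenyl]oxy}-2,3,4-trimethoxy-6-(2,4,6-trimethoxyphenoxy)benzene | Cl/C=C(/Cl)Oc1c(OC)c(OC)c(OC)cc1Oc1c(OC)cc(OC)cc1OC | intermediate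
20 | 1-[(chloroethynyl)oxy]-2,3,4-trimethoxy-6-(2,4,6-trimethoxyphenoxy)benzene | ClC#COc1c(OC)c(OC)c(OC)cc1Oc1c(OC)cc(OC)cc1OC | intermediate (not isolated)
21 | lithium 2-[2,3,4-trimethoxy-6-(2,4,6-trimethoxyphenoxy)phenoxy]ethynide | [Li]C#COc1c(OC)c(OC)c(OC)cc1Oc1c(OC)cc(OC)cc1OC | intermediate (not isolated)
22 | 1-(ethynyloxy)-2,3,4-trimethoxy-6-(2,4,6-trimethoxyphenoxy)benzene | C#COc1c(OC)c(OC)c(OC)cc1Oc1c(OC)cc(OC)cc1OC | intermediate
23 | (3Z)-3-ethoxy-4-(ArDE-oxy)buta-1,3-dien-1-one (vinylketene) | O=C=C/C(OCC)=C/Oc1cc(OC)c(OC)c(OC)c1Oc1cc(OC)c(OC)c(OC)c1 | intermediate (not isolated)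
24 | racemic 3-(ArAB-oxy)-4-[(Z)-1-ethoxy-2-(ArDE-oxy)ethenyl]cyclobut-2-en-1-one | O=C1C=C(Oc2c(OC)c(OC)c(OC)cc2Oc2c(OC)cc(OC)cc2OC)C1/C(OCC)=C/Oc1cc(OC)c(OC)c(OC)c1Oc1cc(OC)c(OC)c(OC)c1 | intermediate (not isolated)
25 | (3E,5Z)-5-ethoxy-3-(ArAB-oxy)-6-(ArDE-oxy)hexa-1,3,5-trien-1-one (dienylketene) | O=C=C/C(Oc1c(OC)c(OC)c(OC)cc1Oc1c(OC)cc(OC)cc1OC)=C\C(OCC)=C\Oc1cc(OC)c(OC)c(OC)c1Oc1cc(OC)c(OC)c(OC)c1 | intermediate (not isolated)
26 | racemic 5-ethoxy-3-(ArAB-oxy)-6-(ArDE-oxy)cyclohexa-2,4-dien-1-one | O=C1C=C(Oc2c(OC)c(OC)c(OC)cc2Oc2c(OC)cc(OC)cc2OC)C=C(OCC)C1Oc1cc(OC)c(OC)c(OC)c1Oc1cc(OC)c(OC)c(OC)c1 | intermediate (not isolated)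
27 | 3-ethoxy-5-[2,3,4-trimethoxy-6-(2,4,6-trimethoxyphenoxy)phenoxy]-2-[3,4,5-trimethoxy-2-(3,4,5-trimethoxyphenoxy)phenoxy]phenol | COc1cc(OC)c(Oc2cc(OC)c(OC)c(OC)c2Oc2cc(O)c(Oc3cc(OC)c(OC)c(OC)c3Oc3cc(OC)c(OC)c(OC)c3)c(OCC)c2)c(OC)c1 | intermediate
28 | 5-[2,3,4-trihydroxy-6-(2,4,6-trihydroxyphenoxy)phenoxy]-2-[3,4,5-trihydroxy-2-(3,4,5-trihydroxyphenoxy)phenoxy]benzene-1,3-diol | Oc1cc(O)c(Oc2cc(O)c(O)c(O)c2Oc2cc(O)c(Oc3cc(O)c(O)c(O)c3Oc3cc(O)c(O)c(O)c3)c(O)c2)c(O)c1 | target

Total step count: 11. Longest linear sequence: 7 steps (steps 5 to 11, from 11 to 28); the D–E branch contributes steps 1 to 4.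

Steps most likely to fail

Step 10. The terminal ynol ether 22 may polymerise, or vinylketene 23 may oligomerise or be intercepted by the product phenol, before the [2+2] takes place; the second ring opening of 24 may also stall. The fallback sets out from phenols 5 and 16 and comes back to the route at target 28, with ring C brought in as a preformed arene. Phenol 5 would be condensed by SNAr (K2CO3, DMF, 100 °C) with the catalogue building block 5-bromo-2-fluoro-3-methoxybenzaldehyde at the fluorine ortho to the formyl group, giving bromo aldehyde F1. Ullmann coupling of the unhindered bromide of F1 with phenol 16 (CuI, picolinic acid, K3PO4, DMSO) should give pentaaryl aldehyde F2. Baeyer–Villiger oxidation with mCPBA should give aryl formate F3, and methanolysis the pentaaryl phenol F4, the methyl ether analogue of 27. Boron tribromide as in step 11 would then give 28.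

Step 4. Aryloxyketene 9 may self-condense faster than it adds to ethoxyacetylene, and the vinylogous ester 10 may be lost by hydrolysis on isolation. The fallback sets out from phenol 5 (with ynol ether 22 as partner) and comes back to the route at 27, bypassing the cyclobutenone by generating the same vinylketene through 1,4-dehydrochlorination. Phenol 5 would be alkylated (K2CO3, NaI, DMF) with commercial ethyl (E)-4-chloro-3-ethoxybut-2-enoate to give crotonate ester F5. Saponification (LiOH, THF/H2O, careful acidification at 0 °C) should give crotonic acid F6, and 1-chloro-N,N,2-trimethylpropenylamine in CH2Cl2 the crotonoyl chloride F7. Slow addition of Et3N to F7 and 22 in toluene, filtration and heating to 80–110 °C should pass through 23 and 24 to 27.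

Step 11. Cleavage of thirteen ethers may stop short, and the three pyrogallol rings may oxidise in air during aqueous isolation and chromatography. The fallback sets out from 27 and comes back at 28 by capture and release. The crude BBr3 product, after evaporation with methanol, would be acetylated directly (Ac2O, pyridine, rt) to the air-stable tetradecaacetate F8. F8 can be purified on silica and freed from partly dealkylated material. Degassed methanolic HCl (from AcCl in MeOH, rt) and evaporation should then give 28 without aqueous handling.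

Further compounds
F1 | step 10 | 5-bromo-3-methoxy-2-[3,4,5-trimethoxy-2-(3,4,5-trimethoxyphenoxy)phenoxy]benzaldehyde | O=Cc1cc(Br)cc(OC)c1Oc1cc(OC)c(OC)c(OC)c1Oc1cc(OC)c(OC)c(OC)c1
F2 | step 10 | 3-methoxy-5-[2,3,4-trimethoxy-6-(2,4,6-trimethoxyphenoxy)phenoxy]-2-[3,4,5-trimethoxy-2-(3,4,5-trimethoxyphenoxy)phenoxy]benzaldehyde | O=Cc1cc(Oc2c(OC)c(OC)c(OC)cc2Oc2c(OC)cc(OC)cc2OC)cc(OC)c1Oc1cc(OC)c(OC)c(OC)c1Oc1cc(OC)c(OC)c(OC)c1
F3 | step 10 | 3-methoxy-5-[2,3,4-trimethoxy-6-(2,4,6-trimethoxyphenoxy)phenoxy]-2-[3,4,5-trimethoxy-2-(3,4,5-trimethoxyphenoxy)phenoxy]phenyl formate | O=COc1cc(Oc2c(OC)c(OC)c(OC)cc2Oc2c(OC)cc(OC)cc2OC)cc(OC)c1Oc1cc(OC)c(OC)c(OC)c1Oc1cc(OC)c(OC)c(OC)c1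
F4 | step 10 | 3-methoxy-5-[2,3,4-trimethoxy-6-(2,4,6-trimethoxyphenoxy)phenoxy]-2-[3,4,5-trimethoxy-2-(3,4,5-trimethoxyphenoxy)phenoxy]phenol | Oc1cc(Oc2c(OC)c(OC)c(OC)cc2Oc2c(OC)cc(OC)cc2OC)cc(OC)c1Oc1cc(OC)c(OC)c(OC)c1Oc1cc(OC)c(OC)c(OC)c1
F5 | step 4 | ethyl (2E)-3-ethoxy-4-[3,4,5-trimethoxy-2-(3,4,5-trimethoxyphenoxy)phenoxy]but-2-enoate | CCO/C(COc1cc(OC)c(OC)c(OC)c1Oc1cc(OC)c(OC)c(OC)c1)=C/C(=O)OCC
F6 | step 4 | (2E)-3-ethoxy-4-[3,4,5-trimethoxy-2-(3,4,5-trimethoxyphenoxy)phenoxy]but-2-enoic acid | CCO/C(COc1cc(OC)c(OC)c(OC)c1Oc1cc(OC)c(OC)c(OC)c1)=C/C(=O)O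
F7 | step 4 | (2E)-3-ethoxy-4-[3,4,5-trimethoxy-2-(3,4,5-trimethoxyphenoxy)phenoxy]but-2-enoyl chloride | CCO/C(COc1cc(OC)c(OC)c(OC)c1Oc1cc(OC)c(OC)c(OC)c1)=C/C(=O)Cl
F8 | step 11 | tetradecaacetate of 28 (every hydroxyl as its acetate) | CC(=O)Oc1cc(OC(C)=O)c(Oc2cc(OC(C)=O)c(OC(C)=O)c(OC(C)=O)c2Oc2cc(OC(C)=O)c(Oc3cc(OC(C)=O)c(OC(C)=O)c(OC(C)=O)c3Oc3cc(OC(C)=O)c(OC(C)=O)c(OC(C)=O)c3)c(OC(C)=O)c2)c(OC(C)=O)c1
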